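The side chain is numbered from the benzylic C1' to C17'. The route rests on cutting the sp3–sp2 bond C7'–C8' at the isolated cis C8'=C9' double bond, remote from the resorcinol ring and from the C15' carbinol. The key step, a Zweifel olefination, unites a 7-arylheptyllithium with an (E)-alkenyl pinacol boronate made by syn hydroboration of a terminal alkyne: in one operation it forms C7'–C8' by a 1,2-shift from boron to carbon and turns the E precursor into the Z olefin. Its precursor is a lithium boronate complex carrying both fragments on boron; boron and iodine are expelled in the same flask. The C15' stereocentre derives from (S)-1,2-epoxybutane.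

Key step: step 8

Step 1
Reactants: 1 5-bromobenzene-1,3-diol
Product: 2 1-bromo-3,5-bis(methoxymethoxy)benzene
Conditions: MOMCl, i-Pr2NEt, CH2Cl2, 0 °C to rt
Reagents that add atoms: chloromethyl methyl ether, COCCl
Why: O-alkylation of both phenols (methoxymethyl acetal protection) should give ethers that withstand Grignard and organolithium reagents, iodine and methoxide and that fall off with acid in the last step.

Step 2
Reactants: 2 1-bromo-3,5-bis(methoxymethoxy)benzene, 3 1,7-dibromoheptane
Product: 5 1-(7-bromoheptyl)-3,5-bis(methoxymethoxy)benzene, via aryl Grignard reagent 4 (not isolated)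
Conditions: Mg, THF, reflux; then 3 (excess), Li2CuCl4 (cat.), THF, 0 °C to rt
Reagents that add atoms: none
Why: Grignard formation followed by copper-catalysed cross-coupling with a primary alkyl bromide (Kochi-type coupling) should attach the seven-carbon chain, the excess of the symmetric dibromide favouring monoarylation.

Step 3
Reactants: 5 1-(7-bromoheptyl)-3,5-bis(methoxymethoxy)benzene
Product: 6 1-(7-iodoheptyl)-3,5-bis(methoxymethoxy)benzene
Conditions: NaI, acetone, reflux
Reagents that add atoms: sodium iodide, [Na+].[I-]
Why: The Finkelstein reaction, an SN2 halide exchange driven by precipitation of NaBr, should give the primary iodide needed for clean lithium–iodine exchange.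

Step 4
Reactants: 7 hex-1-yne, 8 (S)-1,2-epoxybutane
Product: 10 (3S)-dec-5-yn-3-ol, via hex-1-ynyllithium 9 (not isolated)
Conditions: n-BuLi, THF, −78 °C; BF3·OEt2, then 8, −78 °C; then H2O
Reagents that add atoms: none
Why: BF3-promoted opening of the terminal epoxide by the lithium acetylide at its CH2 carbon (Yamaguchi–Hirao alkynylation) leaves the stereocentre of the epoxide untouched, so that it becomes the (S)-configured C15' carbinol.

Step 5
Reactants: 10 (3S)-dec-5-yn-3-ol
Product: 12 (3S)-dec-9-yn-3-ol, via dipotassium alkoxide acetylide 11 (not isolated)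
Conditions: KH, H2N(CH2)3NH2, 0 °C to rt; then H2O
Reagents that add atoms: none
Why: The alkyne zipper reaction should move the triple bond through propargyl and allenyl anions to the chain end, where it is trapped as the terminal acetylide, while the carbinol centre sits as a non-acidic alkoxide and keeps its configuration.

Step 6
Reactants: 12 (3S)-dec-9-yn-3-ol
Product: 13 tert-butyl{[(3S)-dec-9-yn-3-yl]oxy}dimethylsilane
Conditions: TBSCl, imidazole, DMF, rt
Reagents that add atoms: tert-butyldimethylsilyl chloride, CC(C)(C)[Si](C)(C)Cl
Why: Silylation of the secondary alcohol removes the acidic hydroxyl proton that would otherwise consume the alkyllithium of step 8.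

Step 7
Reactants: 13 tert-butyl{[(3S)-dec-9-yn-3-yl]oxy}dimethylsilane
Product: 14 2-[(1E,8S)-8-{[tert-butyl(dimethyl)silyl]oxy}dec-1-en-1-yl]-4,4,5,5-tetramethyl-1,3,2-dioxaborolane
Conditions: HBpin, Cp2Zr(H)Cl (cat.), Et3N (cat.), neat, 60 °C
Reagents that add atoms: pinacolborane, [H]B1OC(C)(C)C(C)(C)O1
Why: Zirconium-catalysed hydroboration of the terminal alkyne is a syn, anti-Markovnikov addition and should therefore place boron on the terminal carbon (the future C8') with exclusive E geometry.

Step 8
Reactants: 6 1-(7-iodoheptyl)-3,5-bis(methoxymethoxy)benzene, 14 2-[(1E,8S)-8-{[tert-butyl(dimethyl)silyl]oxy}dec-1-en-1-yl]-4,4,5,5-tetramethyl-1,3,2-dioxaborolane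
Product: 18 tert-butyl({(3S,9Z)-17-[3,5-bis(methoxymethoxy)phenyl]heptadec-9-en-3-yl}oxy)dimethylsilane, via primary alkyllithium 15 (not isolated), via lithium boronate complex 16 (not isolated), via iodoalkyl boronic ester 17 (not isolated)
Conditions: 6, t-BuLi (2 equiv), Et2O, −78 °C; then 14, THF, −78 °C; then I2, THF, −78 °C; then NaOMe, MeOH, −78 °C to rt
Reagents that add atoms: none
Why: Lithium–iodine exchange converts 6 into the primary alkyllithium 15, which adds to the boron atom of 14 to give the tetracoordinate boronate 16 in which C7' and C8' are both bound to boron. Iodine then activates the electron-rich alkenyl group as an iodonium ion, the heptyl chain undergoes a stereospecific 1,2-metallate shift from boron to C8' anti to iodine to give 17, and methoxide triggers anti elimination of boron and iodide; this is a Zweifel olefination, the closest known reaction type being the iodine-induced coupling of alkenylboronic esters with organolithium reagents. No ring is closed. No lasting stereocentre is created: the two transient stereocentres at C8' and C9' of 17 are set by the anti addition and erased by the anti elimination, which together translate the E geometry of 14 into the Z geometry of C8'=C9', while the remote C15' centre is not touched. The step needs exclusive migration of the heptyl chain, secured because the pinacol oxygen atoms do not migrate and the chain is the only other carbon ligand on boron, and it needs Z over E selectivity, secured by the geometric purity of 14 from syn hydroboration and by the anti/anti stereospecificity. It also needs iodine to attack the boronate and not the electron-rich diether arene, secured by the far higher nucleophilicity of the ate complex at −78 °C and by limiting I2 to about one equivalent; the MOM and TBS ethers tolerate t-BuLi at low temperature, iodine and methoxide.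

Step 9
Reactants: 18 tert-butyl({(3S,9Z)-17-[3,5-bis(methoxymethoxy)phenyl]heptadec-9-en-3-yl}oxy)dimethylsilane
Product: 19 Hansfordiol G
Conditions: HCl, MeOH, 45 °C
Reagents that add atoms: none
Why: Acid-catalysed acetal solvolysis and desilylation should remove both MOM groups and the TBS ether in one operation, methanol trapping the methoxymethyl cation as dimethoxymethane, while the isolated Z olefin and the secondary carbinol are inert to dilute methanolic HCl.

Compound list
1 | 5-bromobenzene-1,3-diol | Oc1cc(O)cc(Br)c1 | starting material
2 | 1-bromo-3,5-bis(methoxymethoxy)benzene | COCOc1cc(OCOC)cc(Br)c1 | intermediate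
3 | 1,7-dibromoheptane | BrCCCCCCCBr | starting material
4 | [3,5-bis(methoxymethoxy)phenyl]magnesium bromide (formed in the flask) | COCOc1cc(OCOC)cc([Mg]Br)c1 | intermediate
5 | 1-(7-bromoheptyl)-3,5-bis(methoxymethoxy)benzene | COCOc1cc(OCOC)cc(CCCCCCCBr)c1 | intermediate
6 | 1-(7-iodoheptyl)-3,5-bis(methoxymethoxy)benzene | COCOc1cc(OCOC)cc(CCCCCCCI)c1 | intermediate
7 | hex-1-yne | CCCCC#C | starting material
8 | (S)-1,2-epoxybutane, (2S)-2-ethyloxirane | CC[C@H]1CO1 | starting material
9 | hex-1-yn-1-yllithium (formed in the flask) | [Li]C#CCCCC | intermediate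
10 | (3S)-dec-5-yn-3-ol | CC[C@H](O)CC#CCCCC | intermediate
11 | dipotassium (3S)-dec-9-yn-10-id-3-olate (formed in the flask) | [K+].[K+].CC[C@H]([O-])CCCCCC#[C-] | intermediate
12 | (3S)-dec-9-yn-3-ol | CC[C@H](O)CCCCCC#C | intermediate
13 | tert-butyl{[(3S)-dec-9-yn-3-yl]oxy}dimethylsilane | CC[C@H](O[Si](C)(C)C(C)(C)C)CCCCCC#C | intermediate
14 | 2-[(1E,8S)-8-{[tert-butyl(dimethyl)silyl]oxy}dec-1-en-1-yl]-4,4,5,5-tetramethyl-1,3,2-dioxaborolane | CC[C@H](O[Si](C)(C)C(C)(C)C)CCCCC/C=C/B1OC(C)(C)C(C)(C)O1 | intermediate
15 | {7-[3,5-bis(methoxymethoxy)phenyl]heptyl}lithium (formed in the flask) | [Li]CCCCCCCc1cc(OCOC)cc(OCOC)c1 | intermediate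
16 | lithium [(1E,8S)-8-{[tert-butyl(dimethyl)silyl]oxy}dec-1-en-1-yl]{7-[3,5-bis(methoxymethoxy)phenyl]heptyl}(pinacolato)borate (formed in the flask) | [Li+].CC[C@H](O[Si](C)(C)C(C)(C)C)CCCCC/C=C/[B-]1(CCCCCCCc2cc(OCOC)cc(OCOC)c2)OC(C)(C)C(C)(C)O1 | intermediate
17 | beta-iodoalkyl pinacol boronic ester, the anti adduct of iodine and the migrated heptyl chain across C8'=C9' (formed in the flask as two diastereomers, both (15'S); C8' and C9' left open in the SMILES) | CC[C@H](O[Si](C)(C)C(C)(C)C)CCCCCC(I)C(CCCCCCCc1cc(OCOC)cc(OCOC)c1)B1OC(C)(C)C(C)(C)O1 | intermediate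
18 | tert-butyl({(3S,9Z)-17-[3,5-bis(methoxymethoxy)phenyl]heptadec-9-en-3-yl}oxy)dimethylsilane | CC[C@H](O[Si](C)(C)C(C)(C)C)CCCCC/C=C\CCCCCCCc1cc(OCOC)cc(OCOC)c1 | intermediate
19 | Hansfordiol G, 5-[(8Z,15S)-15-hydroxyheptadec-8-en-1-yl]benzene-1,3-diol | CC[C@H](O)CCCCC/C=C\CCCCCCCc1cc(O)cc(O)c1 | target

Total step count: 9.
Longest linear sequence: 6 steps (steps 4 to 9, from hex-1-yne and (S)-1,2-epoxybutane); the aryl branch (steps 1 to 3) joins at step 8.

Steps most likely to fail

Step 8 (key step). The boronate complex may form incompletely if the alkyllithium is quenched by proton transfer from the ring position between the two acetal oxygens or if the lithium–iodine exchange is not clean. Iodine may also attack the electron-rich arene, and any leak in the anti/anti sequence would erode the Z geometry. The fallback sets out from 13 (and uses 6) and comes back at 18. Deprotonation of 13 with n-BuLi in THF/DMPU and SN2 alkylation of the acetylide with iodide 6 should form the same C7'–C8' bond and give the internal alkyne tert-butyl({(3S)-17-[3,5-bis(methoxymethoxy)phenyl]heptadec-9-yn-3-yl}oxy)dimethylsilane F1. Lindlar semi-hydrogenation of F1 (H2, Pd on CaCO3 poisoned with Pb(OAc)2, quinoline, hexane) should then deliver the Z olefin 18 by syn addition of hydrogen.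

Step 5. The triple bond may migrate incompletely and stall at internal alkyne or allene isomers, and the strongly basic medium may degrade the material. The fallback sets out from 8 and comes back at 14, bypassing the alkyne altogether. Opening of 8 at its CH2 carbon with hex-5-en-1-ylmagnesium bromide F2 (from 6-bromohex-1-ene and Mg) under CuI catalysis in THF at −30 °C should give (3S)-dec-9-en-3-ol F3. Silylation with TBSCl and imidazole should give tert-butyl{[(3S)-dec-9-en-3-yl]oxy}dimethylsilane F4. Cross-metathesis of F4 with pinacol vinylboronate under the second-generation Grubbs catalyst in refluxing CH2Cl2 should then give 14, the E geometry arising under thermodynamic control; the geometric purity of 14 would have to be checked before step 8.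

Step 2. Magnesium insertion into the electron-rich aryl bromide may be sluggish, and the coupling may suffer from biaryl homocoupling or from double arylation of the dibromide. The fallback sets out from 2 and comes back at 5, replacing the Grignard alkylation by a palladium-catalysed sp2–sp3 coupling. Hydroboration of 7-bromohept-1-ene with 9-BBN-H in THF should give 9-(7-bromoheptyl)-9-borabicyclo[3.3.1]nonane F5. B-alkyl Suzuki–Miyaura coupling of F5 with 2 (Pd(dppf)Cl2, K3PO4, THF/DMF/H2O, 50 °C) should give 5; the primary carbon–bromine bond is expected to be inert to zerovalent palladium carrying dppf under these conditions.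

Further compounds
F1 | step 8 | tert-butyl({(3S)-17-[3,5-bis(methoxymethoxy)phenyl]heptadec-9-yn-3-yl}oxy)dimethylsilane | CC[C@H](O[Si](C)(C)C(C)(C)C)CCCCCC#CCCCCCCCc1cc(OCOC)cc(OCOC)c1
F2 | step 5 | hex-5-en-1-ylmagnesium bromide | C=CCCCC[Mg]Br
F3 | step 5 | (3S)-dec-9-en-3-ol | CC[C@H](O)CCCCCC=C
F4 | step 5 | tert-butyl{[(3S)-dec-9-en-3-yl]oxy}dimethylsilane | CC[C@H](O[Si](C)(C)C(C)(C)C)CCCCCC=C
F5 | step 2 | 9-(7-bromoheptyl)-9-borabicyclo[3.3.1]nonane | BrCCCCCCCB1C2CCCC1CCC2
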